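Locants: C1 = methyl-bearing ring-fusion carbon; C2, C3 = cyclopentane CH2; C4 = ring CH carrying the side chain; C5 = oxygen-bearing ring-fusion carbon; C6, C7 = CH2CH2 bridge; C8 = methyl-bearing ether carbon; C9 = carbinol carbon; C10 = CH2 between C9 and C1; C11 = side-chain CH; C12 = its CH2O.
Retrosynthetic cuts, in order: the aryl ester at C12–O; the ether bond C8–O (back to a C8=C9 alkene and a C5 hydroxyl); the C4–C5 bond together with the lactone C12–O bond; then C4=C11 (olefination), C1–C2 (allylation), C8=C9 (ring-closing metathesis) and C1–C5 (ketone synthesis).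
Forward: the cycloheptenone is made first, quaternary C1 is installed on it, cyclopentane and γ-lactone are closed together by SmI2, and the oxygen bridge of the 8-oxabicyclo[3.2.1]octane is closed last, after the vanillate is attached.
What makes the key step possible: ring-fusion carbon C5 bears oxygen and no hydrogen, its neighbours are quaternary C1 and methine C4, and the chain on C4 reaches oxygenated C12 two atoms out; the atoms O, C5, C4, C11, C12 therefore close to a γ-lactone fused to the cyclopentane, which is the adduct of a C5 ketyl with the β-carbon of a C4=C11 unsaturated ester.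
Stereochemistry: C1 from a palladium–phosphinooxazoline allylation; C5, C4 and C11 from the ketyl cyclisation (cis fusion relayed from C1, chelation of the Z-enoate, enolate protonation); C8 and C9 from anti opening of a C8–C9 epoxide by the C5 hydroxyl.

Key step: step 9

Remark: O-benzylvanillic acid 19 is taken as a purchased compound (it is one benzylation and saponification away from vanillic acid); descriptors given with C1–C12 refer to the locants above.

Step 1
Reactants: 1 4-methylpent-4-enoic acid
Product: 3 N-methoxy-N,4-dimethylpent-4-enamide, via 1-(4-methylpent-4-enoyl)imidazole 2 (not isolated)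
Conditions: CDI, CH2Cl2, rt; then MeNHOMe·HCl, rt
Reagents that add atoms: 1,1'-carbonyldiimidazole, O=C(n1ccnc1)n1ccnc1 (imidazolyl group of 2 only); N,O-dimethylhydroxylamine hydrochloride, CNOC.Cl
Why: Acyl imidazole formation followed by aminolysis is the standard Weinreb amide synthesis, and the unactivated 1,1-disubstituted alkene is not touched.

Step 2
Reactants: 3 N-methoxy-N,4-dimethylpent-4-enamide; 4 4-bromopent-1-ene
Product: 6 4,8-dimethylnona-1,8-dien-5-one (racemic), via pent-4-en-2-ylmagnesium bromide 5 (not isolated)
Conditions: 4, Mg, THF, 0 to 20 °C; then 3, THF, 0 °C; aq. HCl work-up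
Reagents that add atoms: magnesium, [Mg] (in 5 only)
Why: Grignard addition to a Weinreb amide stops at the ketone because the magnesium-chelated tetrahedral adduct survives until work-up; the reagent is made and used cold so that the slow cyclopropylmethyl rearrangement of the secondary homoallyl reagent should not compete, and the racemic α-centre is of no consequence because step 4 removes it.

Step 3
Reactants: 6 4,8-dimethylnona-1,8-dien-5-one
Product: 7 2,5-dimethylcyclohept-4-en-1-one (racemic)
Conditions: second-generation Grubbs catalyst [RuCl2(=CHPh)(H2IMes)(PCy3)] (3 mol%), CH2Cl2 (0.01 M), 40 °C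
Reagents that add atoms: none
Why: Ring-closing metathesis of a monosubstituted with a 1,1-disubstituted alkene to a trisubstituted cycloheptene is routine with this catalyst at high dilution, loss of ethene driving the closure of the seven-membered ring (C8=C9).

Step 4
Reactants: 7 2,5-dimethylcyclohept-4-en-1-one
Product: 8 [(2,5-dimethylcyclohepta-1,4-dien-1-yl)oxy]trimethylsilane
Conditions: TMSCl, NaI, Et3N, MeCN, rt
Reagents that add atoms: chlorotrimethylsilane, C[Si](C)(C)Cl
Why: Equilibrating silylation with iodotrimethylsilane generated in the flask (thermodynamic silyl enol ether formation) should favour the tetrasubstituted C1=C5 enol ether over the C5=C6 isomer, as with 2-methylcycloalkanones in general, and it erases the racemic C1 centre.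

Step 5
Reactants: 8 [(2,5-dimethylcyclohepta-1,4-dien-1-yl)oxy]trimethylsilane
Product: 9 (2R)-2,5-dimethyl-2-(prop-2-en-1-yl)cyclohept-4-en-1-one
Conditions: Pd2(dba)3 (2.5 mol%), (S)-t-BuPHOX [(S)-4-tert-butyl-2-(2-diphenylphosphinophenyl)-4,5-dihydrooxazole] (6.25 mol%), diallyl carbonate (1.05 equiv), Bu4N[Ph3SiF2] (35 mol%), THF, 25 °C
Reagents that add atoms: diallyl carbonate, C=CCOC(=O)OCC=C
Why: Enantioselective Tsuji allylation in its silyl enol ether variant, in which fluoride frees the tetrasubstituted enolate, zerovalent palladium ionises diallyl carbonate with loss of CO2, and C–C bond formation on the phosphinooxazoline-bound allylpalladium enolate sets quaternary C1; the (S)-ligand is chosen because it gives 2-allyl-2-methylcycloalkanones with the spatial arrangement that is (R) here, where the ring CH2 outranks allyl.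

Step 6
Reactants: 9 (2R)-2,5-dimethyl-2-(prop-2-en-1-yl)cyclohept-4-en-1-one
Product: 11 (2R)-2-(3-hydroxypropyl)-2,5-dimethylcyclohept-4-en-1-one, via B-alkyl-9-borabicyclo[3.3.1]nonane 10 (not isolated)
Conditions: 9-BBN (1.2 equiv), THF, 0 °C to rt; then NaOH, H2O2, H2O, 0 °C
Reagents that add atoms: 9-borabicyclo[3.3.1]nonane, B1C2CCCC1CCC2 (in 10 only); hydrogen peroxide, OO
Why: Hydroboration–oxidation, in which 9-BBN adds anti-Markovnikov to the monosubstituted alkene much faster than to the trisubstituted ring alkene or the hindered α-quaternary ketone, and any C5 carbinol from over-reduction is returned to the ketone in step 7.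

Step 7
Reactants: 11 (2R)-2-(3-hydroxypropyl)-2,5-dimethylcyclohept-4-en-1-one
Product: 12 3-[(1R)-1,4-dimethyl-7-oxocyclohept-3-en-1-yl]propanal
Conditions: Dess–Martin periodinane, CH2Cl2, 0 °C to rt
Reagents that add atoms: none
Why: Dess–Martin oxidation takes the primary alcohol to the aldehyde without base, which avoids aldol closure of the 1,5-keto aldehyde and leaves quaternary C1 untouched.

Step 8
Reactants: 12 3-[(1R)-1,4-dimethyl-7-oxocyclohept-3-en-1-yl]propanal; 13 methyl 2-[bis(2,2,2-trifluoroethoxy)phosphoryl]propanoate
Product: 15 methyl (2Z)-5-[(1R)-1,4-dimethyl-7-oxocyclohept-3-en-1-yl]-2-methylpent-2-enoate, via potassium phosphonate carbanion 14 (not isolated)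
Conditions: 13, KN(SiMe3)2, 18-crown-6, THF, −78 °C; then 12, −78 °C
Reagents that add atoms: potassium bis(trimethylsilyl)amide, [K+].C[Si](C)(C)[N-][Si](C)(C)C (potassium of 14 only)
Why: Still–Gennari olefination, in which the bis(trifluoroethyl)phosphonate anion with a dissociated potassium counter-ion eliminates under kinetic control to the Z-trisubstituted enoate, and the aldehyde reacts in preference to the hindered ketone.

Step 9
Reactants: 15 methyl (2Z)-5-[(1R)-1,4-dimethyl-7-oxocyclohept-3-en-1-yl]-2-methylpent-2-enoate
Product: 17 tricyclic γ-lactone (1R,4R,5S,11S) of the cis-fused hydroazulene (lactone ring O–C5–C4–C11–C12; C8=C9 retained), via hydroxy ester 16 (not isolated)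
Conditions: SmI2 (2.5 equiv), t-BuOH (2 equiv), THF, −78 °C to rt
Reagents that add atoms: none
Why: Electron transfer from divalent samarium to the C5 ketone gives a ketyl that adds to C4, the β-carbon of the Z-enoate, in a 5-exo-trig radical closure of the cyclopentane (ketyl–olefin cyclisation onto an α,β-unsaturated ester, a known samarium diiodide reaction type); a second electron turns the C11 radical into a trivalent samarium enolate that t-BuOH protonates, and the tertiary C5 alkoxide of 16 then attacks the methyl ester in a 5-exo-trig acyl substitution to close the γ-lactone. C5 is controlled by C1, because the three-atom tether can reach only the ketyl face on which it is held, so the hydroazulene should be cis-fused with the oxygen syn to the C1 methyl. C4 is controlled by chelation: with the Z-enoate the ester carbonyl can bind the samarium on the ketyl oxygen in the chair-like transition state, which places C11 syn to the C5 oxygen, and only this adduct can lactonise, so an anti adduct stays open-chain and is removed by chromatography. C11 is set by C-protonation of the enolate by the bulky alcohol on the face remote from quaternary C5 (the convex face of the forming oxabicyclo[3.3.0]octanone), which leaves the C11 methyl on the concave side as the target requires. The step needs chemoselectivity for the ketone–enoate pair over the trisubstituted C8=C9 alkene and it needs the chelate to persist; the isolated alkene is not reduced by SmI2 in THF, and HMPA is left out so that the ester stays bound to samarium.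

Step 10
Reactants: 17 tricyclic γ-lactone
Product: 18 (2S)-2-[(1R,3aR,8aS)-8a-hydroxy-3a,6-dimethyl-1,2,3,3a,4,7,8,8a-octahydroazulen-1-yl]propan-1-ol (the C5,C12-diol)
Conditions: LiAlH4, THF, 0 °C to rt; H2O/NaOH work-up
Reagents that add atoms: none
Why: Hydride reduction of the lactone gives the primary C12 carbinol and frees the tertiary C5 hydroxyl; the isolated alkene is inert and C11 is not epimerised because hydride addition is much faster than enolisation.

Step 11
Reactants: 18 C5,C12-diol; 19 4-(benzyloxy)-3-methoxybenzoic acid
Product: 20 C12 4-(benzyloxy)-3-methoxybenzoate of diol 18 (C5 hydroxyl free)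
Conditions: EDC·HCl, DMAP (cat.), CH2Cl2, 0 °C to rt
Reagents that add atoms: none
Why: Carbodiimide (Steglich) esterification should acylate only the primary C12 hydroxyl, the tertiary ring-fusion hydroxyl being too hindered, and the benzyl ether keeps the phenol out of the acylation.

Step 12
Reactants: 20 C12 4-(benzyloxy)-3-methoxybenzoate
Product: 22 O-benzyl ether of the target (5,8-oxide with 9-hydroxyl), via 8,9-epoxide 21 (not isolated)
Conditions: mCPBA, CH2Cl2, 0 °C to rt; then CSA (10 mol%), rt
Reagents that add atoms: 3-chloroperoxybenzoic acid, OOC(=O)c1cccc(Cl)c1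
Why: Prilezhaev epoxidation followed by acid-catalysed transannular epoxide opening, a sequence known for carotol-type 5-hydroxy-8-enes of this skeleton; the epoxide on the face opposite to the C5 hydroxyl and C1 methyl is attacked at tertiary C8 by the C5 oxygen with inversion (Markovnikov opening), which closes the 8-oxabicyclo[3.2.1]octane and leaves the C9 hydroxyl trans to the bridge, so C8 and C9 both follow from the epoxide face.

Step 13
Reactants: 22 O-benzyl ether of the target
Product: 23 CNP0277205.1
Conditions: H2 (1 atm), Pd/C (10 wt% Pd), EtOAc, rt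
Reagents that add atoms: none
Why: Hydrogenolysis of the benzyl aryl ether frees the phenol, while the aroyl ester, the tertiary ether bridge and the secondary alcohol are inert and no alkene remains.

Compound list
1 | 4-methylpent-4-enoic acid | C=C(C)CCC(=O)O | starting material
2 | 1-(4-methylpent-4-enoyl)imidazole | C=C(C)CCC(=O)n1ccnc1 | intermediate
3 | N-methoxy-N,4-dimethylpent-4-enamide | C=C(C)CCC(=O)N(C)OC | intermediate
4 | 4-bromopent-1-ene (racemic) | CC(Br)CC=C | starting material
5 | pent-4-en-2-ylmagnesium bromide | C=CCC(C)[Mg]Br | intermediate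
6 | 4,8-dimethylnona-1,8-dien-5-one (racemic) | C=CCC(C)C(=O)CCC(C)=C | intermediate
7 | 2,5-dimethylcyclohept-4-en-1-one (racemic) | CC1CC=C(C)CCC1=O | intermediate
8 | [(2,5-dimethylcyclohepta-1,4-dien-1-yl)oxy]trimethylsilane | CC1=C(O[Si](C)(C)C)CCC(C)=CC1 | intermediate
9 | (2R)-2,5-dimethyl-2-(prop-2-en-1-yl)cyclohept-4-en-1-one | C=CC[C@]1(C)CC=C(C)CCC1=O | intermediate
10 | 9-{3-[(1R)-1,4-dimethyl-7-oxocyclohept-3-en-1-yl]propyl}-9-borabicyclo[3.3.1]nonane | C1CC2CCCC(C1)B2CCC[C@]3(C)CC=C(C)CCC3=O | intermediate
11 | (2R)-2-(3-hydroxypropyl)-2,5-dimethylcyclohept-4-en-1-one | OCCC[C@]1(C)CC=C(C)CCC1=O | intermediate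
12 | 3-[(1R)-1,4-dimethyl-7-oxocyclohept-3-en-1-yl]propanal | O=CCC[C@]1(C)CC=C(C)CCC1=O | intermediate
13 | methyl 2-[bis(2,2,2-trifluoroethoxy)phosphoryl]propanoate | COC(=O)C(C)P(=O)(OCC(F)(F)F)OCC(F)(F)F | starting material
14 | potassium salt (α-carbanion) of phosphonate 13 | [K+].COC(=O)[C-](C)P(=O)(OCC(F)(F)F)OCC(F)(F)F | intermediate
15 | methyl (2Z)-5-[(1R)-1,4-dimethyl-7-oxocyclohept-3-en-1-yl]-2-methylpent-2-enoate | COC(=O)/C(C)=C\CC[C@]1(C)CC=C(C)CCC1=O | intermediate
16 | methyl (2S)-2-[(1R,3aR,8aS)-8a-hydroxy-3a,6-dimethyl-1,2,3,3a,4,7,8,8a-octahydroazulen-1-yl]propanoate | COC(=O)[C@@H](C)[C@H]1CC[C@]2(C)CC=C(C)CC[C@]12O | intermediate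
17 | γ-lactone (1R,4R,5S,11S): lactone ring O–C5–C4–C11(CH3)–C12(=O) cis-fused to the cyclopentane of the cis-fused 1,8-dimethylhydroazulene, C8=C9 alkene, C1 methyl, C5 oxygen and C4–C11 bond on one face | O=C1[C@@H](C)[C@H]2CC[C@]3(C)CC=C(C)CC[C@]23O1 | intermediate
18 | (2S)-2-[(1R,3aR,8aS)-8a-hydroxy-3a,6-dimethyl-1,2,3,3a,4,7,8,8a-octahydroazulen-1-yl]propan-1-ol | OC[C@@H](C)[C@H]1CC[C@]2(C)CC=C(C)CC[C@]12O | intermediate
19 | 4-(benzyloxy)-3-methoxybenzoic acid | COc1cc(C(=O)O)ccc1OCc1ccccc1 | starting material
20 | (2S)-2-[(1R,3aR,8aS)-8a-hydroxy-3a,6-dimethyl-1,2,3,3a,4,7,8,8a-octahydroazulen-1-yl]propyl 4-(benzyloxy)-3-methoxybenzoate | COc1cc(C(=O)OC[C@@H](C)[C@H]2CC[C@]3(C)CC=C(C)CC[C@]23O)ccc1OCc1ccccc1 | intermediate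
21 | (8R,9S)-8,9-epoxide of 20, epoxide oxygen on the ring face opposite to the C5 hydroxyl | COc1cc(C(=O)OC[C@@H](C)[C@H]2CC[C@]3(C)C[C@@H]4O[C@]4(C)CC[C@]23O)ccc1OCc1ccccc1 | intermediate
22 | O-benzyl ether of the target: (1R,4R,5S,8S,9S,11S)-5,8-epoxy-9-hydroxy compound with C12 4-(benzyloxy)-3-methoxybenzoate | COc1cc(C(=O)OC[C@@H](C)[C@H]2CC[C@]3(C)C[C@H](O)[C@]4(C)CC[C@]23O4)ccc1OCc1ccccc1 | intermediate
23 | CNP0277205.1, (1R,4R,5S,8S,9S,11S)-5,8-epoxy-9-hydroxy compound with C12 vanillate | COc1cc(C(=O)OC[C@@H](C)[C@H]2CC[C@]3(C)C[C@H](O)[C@]4(C)CC[C@]23O4)ccc1O | target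

Total step count: 13. Longest linear sequence: 13 steps (1 to 23).

Steps most likely to fail

Step 9. Two processes may go wrong. Attack of the ketyl on the enoate face that puts C11 anti to the C5 oxygen gives an adduct that cannot lactonise; this costs material only. More serious is unselective C-protonation of the samarium enolate, which would scramble C11 inside the lactone fraction. The fallback sets out from 15 and comes back at 17; it sets C11 after the reductive step and not during it. The cyclisation of 15 is run with MeOH as a small proton donor without regard to C11. Beside 16 it then gives the C11-epimeric hydroxy ester F1, which closes to the C11-epimeric lactone F2. The lactone mixture (17 and F2) is treated with LiN(iPr)2 in THF at −78 °C, so that both epimers converge on the lithium enolate F3. This is quenched at −78 °C with 2,6-di-tert-butyl-4-methylphenol. Kinetic protonation of a cis-fused bicyclic lactone enolate on its convex face is known chemistry and should return 17.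

Step 5. Enantioselectivity may erode on the seven-membered enolate, and the C5=C6 enol ether carried over from step 4 would be allylated at C6. A shortfall in enantiomeric purity could also be made up by recrystallising diol 18. The fallback sets out from 7 and comes back at 12, bypassing steps 4 to 7; it is a chiral-imine Michael addition that is regiospecific for the more substituted α-carbon. Ketone 7 is condensed with (R)-1-phenylethylamine (TsOH cat., toluene, Dean–Stark) to the imine F4. Methyl acrylate (THF, 40 °C) reacts through the more substituted secondary enamine tautomer on the face away from the phenyl group to give the adduct imine F5; the (R)-amine is chosen from the known sense of this reaction with 2-methylcycloalkanones. Hydrolysis with aqueous AcOH gives the keto ester F6. LiAlH4 reduces ester and ketone to the diol F7, and Dess–Martin periodinane oxidises both carbinols to keto aldehyde 12.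

Step 2. The secondary homoallylic Grignard reagent may isomerise through the cyclopropylmethyl species to the primary 2-methylbut-3-enyl isomer, and Wurtz coupling may consume the bromide; both divert the nucleophile. The fallback sets out from 2 and comes back at 6 without an organomagnesium reagent. Acyl imidazole 2 acylates the lithium enolate of allyl propanoate (2 equiv, made with LiN(iPr)2, THF, −78 °C; Claisen-type C-acylation) to give the allyl β-keto ester F8. Pd(PPh3)4 (cat., THF, rt) then brings about Tsuji decarboxylative allylation: zerovalent palladium ionises the allyl ester, CO2 is lost, and the allyl group is delivered to the carbon that carried the carboxyl group, which gives 6.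

Further compounds
F1 | step 9 | methyl (2R)-2-[(1R,3aR,8aS)-8a-hydroxy-3a,6-dimethyl-1,2,3,3a,4,7,8,8a-octahydroazulen-1-yl]propanoate (C11 epimer of 16) | COC(=O)[C@H](C)[C@H]1CC[C@]2(C)CC=C(C)CC[C@]12O
F2 | step 9 | C11 epimer of lactone 17, (1R,4R,5S,11R) | O=C1[C@H](C)[C@H]2CC[C@]3(C)CC=C(C)CC[C@]23O1
F3 | step 9 | lithium enolate of lactones 17 and F2 | [Li+].[O-]C1=C(C)[C@H]2CC[C@]3(C)CC=C(C)CC[C@]23O1
F4 | step 5 | (1R)-N-(2,5-dimethylcyclohept-4-en-1-ylidene)-1-phenylethanamine | C[C@@H](N=C1CCC(C)=CCC1C)c1ccccc1
F5 | step 5 | methyl 3-[(1R)-1,4-dimethyl-7-{[(1R)-1-phenylethyl]imino}cyclohept-3-en-1-yl]propanoate | C[C@@H](N=C1CCC(C)=CC[C@@]1(C)CCC(=O)OC)c1ccccc1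
F6 | step 5 | methyl 3-[(1R)-1,4-dimethyl-7-oxocyclohept-3-en-1-yl]propanoate | COC(=O)CC[C@]1(C)CC=C(C)CCC1=O
F7 | step 5 | (2R)-2-(3-hydroxypropyl)-2,5-dimethylcyclohept-4-en-1-ol (both C1 carbinol epimers) | OCCC[C@]1(C)CC=C(C)CCC1O
F8 | step 2 | prop-2-en-1-yl 2,6-dimethyl-3-oxohept-6-enoate (racemic) | C=CCOC(=O)C(C)C(=O)CCC(C)=C
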